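**Retrosynthetic overview**

1. Locants: C10 = quaternary ring carbon (CH3, vinyl C1=C2); C9 = ring CH2; C8 = ring CH–O(ester); C7 and C6 = ring-fusion carbons (C6 carries the lactone oxygen O6); C5 = ring CH with the isopropenyl group; C11 = C(CH3)(OAc); C12 = lactone C=O.
2. Enabling feature: on the cyclohexane ring the vinyl carbon C1 (on C10) and O6 (on C6) are cis and 1,3-diaxial, so C1 can be carried as the carbonyl of a temporary γ-butyrolactone ring O6–C1(=O)–C10–C5–C6; this makes C10 an α-acyl radical site, and the small ring fixes the facial course at C10 and allows ring closure on one face only.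
3. Key disconnection: C9–C10 and C7–C8 in one radical [4+2] annulation between a monocyclic α-bromo-γ-lactone carrying an acrylate on C6 and a vinyl silyl ether (C9=C8–O), giving a 6-oxabicyclo[3.2.1]octan-7-one with C10, C8 and C7 set.
4. Ring order: butyrolactone ring from a chiral-pool butenolide (C6 from the pool, C5 by anti conjugate addition), then the cyclohexane ring (key step), then the temporary lactone is opened by DIBAL-H/Wittig (C1=O becomes the vinyl group) and the freed O6 closes the cis-fused γ-lactone of the target.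
5. End game: C11 by α-hydroxylation followed by methylation on the exo face of the cis-fused lactone enolate; acetylation, desilylation and esterification of O8 come last.

Key step: step 7

Remark (assumption): (R)-5-(hydroxymethyl)furan-2(5H)-one (1), the antipode of the common glutamic-acid-derived butenolide, is taken as a purchasable chiral-pool compound; all stereochemistry derives from it.

**Step 1**
Reactants: 1 (R)-5-(hydroxymethyl)furan-2(5H)-one
Product: 2 (R)-5-{[(tert-butyldimethylsilyl)oxy]methyl}furan-2(5H)-one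
Conditions: TBSCl, imidazole, DMF, 0 °C to rt
Reagents that add atoms: tert-butyldimethylsilyl chloride, CC(C)(C)[Si](C)(C)Cl
Why: Imidazole-promoted silylation of the primary alcohol leaves the stereocentre untouched and provides the bulky group that directs step 2.

**Step 2**
Reactants: 2 (R)-5-{[(tert-butyldimethylsilyl)oxy]methyl}furan-2(5H)-one
Product: 4 (3R,4S,5R)-5-{[(tert-butyldimethylsilyl)oxy]methyl}-3-methyl-4-(prop-1-en-2-yl)dihydrofuran-2(3H)-one, via bromomagnesium enolate 3 (not isolated)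
Conditions: CH2=C(CH3)MgBr, CuBr·SMe2 (10 mol%), THF, −40 °C; then MeI, DMPU, −40 to 0 °C
Reagents that add atoms: isopropenylmagnesium bromide, C=C(C)[Mg]Br; iodomethane, CI
Why: Copper-catalysed conjugate addition of the Grignard reagent to the butenolide should occur anti to the silyloxymethyl group (this sets C5), and the enolate is then methylated anti to the new isopropenyl group (tandem conjugate addition–enolate alkylation).

**Step 3**
Reactants: 4 (3R,4S,5R)-5-{[(tert-butyldimethylsilyl)oxy]methyl}-3-methyl-4-(prop-1-en-2-yl)dihydrofuran-2(3H)-one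
Product: 6 (3R,4S,5R)-3-bromo-5-{[(tert-butyldimethylsilyl)oxy]methyl}-3-methyl-4-(prop-1-en-2-yl)dihydrofuran-2(3H)-one, via lithium enolate 5 (not isolated)
Conditions: LDA, THF, −78 °C; then BrCCl2CCl2Br, −78 °C
Reagents that add atoms: 1,2-dibromo-1,1,2,2-tetrachloroethane, BrC(Cl)(Cl)C(Cl)(Cl)Br
Why: Enolate bromination with a mild electrophilic bromine donor should give the tertiary α-bromo lactone (radical precursor), bromine entering anti to the isopropenyl group; this centre becomes planar again in step 7, so its configuration is of no consequence.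

**Step 4**
Reactants: 6 (3R,4S,5R)-3-bromo-5-{[(tert-butyldimethylsilyl)oxy]methyl}-3-methyl-4-(prop-1-en-2-yl)dihydrofuran-2(3H)-one
Product: 7 (3R,4S,5R)-3-bromo-5-(hydroxymethyl)-3-methyl-4-(prop-1-en-2-yl)dihydrofuran-2(3H)-one
Conditions: HF·pyridine, THF, 0 °C to rt
Reagents that add atoms: none
Why: Fluoride cleavage of the primary silyl ether under weakly acidic conditions avoids base, so the tertiary bromide should not undergo dehydrobromination.

**Step 5**
Reactants: 7 (3R,4S,5R)-3-bromo-5-(hydroxymethyl)-3-methyl-4-(prop-1-en-2-yl)dihydrofuran-2(3H)-one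
Product: 8 (2R,3S,4R)-4-bromo-4-methyl-5-oxo-3-(prop-1-en-2-yl)tetrahydrofuran-2-carbaldehyde
Conditions: Dess–Martin periodinane, CH2Cl2, 0 °C to rt
Reagents that add atoms: none
Why: Dess–Martin oxidation converts the primary alcohol to the aldehyde under neutral conditions, which should avoid epimerization at the adjacent oxygen-bearing carbon.

**Step 6**
Reactants: 8 (2R,3S,4R)-4-bromo-4-methyl-5-oxo-3-(prop-1-en-2-yl)tetrahydrofuran-2-carbaldehyde; 9 tert-butyl (triphenylphosphoranylidene)acetate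
Product: 10 tert-butyl (E)-3-[(2S,3S,4R)-4-bromo-4-methyl-5-oxo-3-(prop-1-en-2-yl)tetrahydrofuran-2-yl]prop-2-enoate
Conditions: CH2Cl2, 0 °C to rt
Reagents that add atoms: none
Why: Wittig olefination with a stabilized ylide in an aprotic solvent should give the (E)-acrylate, and the ylide is too weakly basic to epimerize the aldehyde or eliminate HBr.

**Step 7**
Reactants: 10 tert-butyl (E)-3-[(2S,3S,4R)-4-bromo-4-methyl-5-oxo-3-(prop-1-en-2-yl)tetrahydrofuran-2-yl]prop-2-enoate; 11 tert-butyldimethyl(vinyloxy)silane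
Product: 14 tert-butyl 2-[(1R,3R,4R,5R,8R)-3-[(tert-butyldimethylsilyl)oxy]-1-methyl-7-oxo-8-(prop-1-en-2-yl)-6-oxabicyclo[3.2.1]octan-4-yl]acetate, via open-chain silyloxy radical 12 (not isolated), via bicyclic ester radical 13 (not isolated)
Conditions: 11 (10 equiv), (Me3Si)3SiH (1.3 equiv, added over 8 h), AIBN (20 mol%), PhH (0.01 M), 80 °C
Reagents that add atoms: none
Why: The silyl radical abstracts bromine from 10; the electrophilic tertiary α-lactone radical at C10 cannot reach the acrylate directly (only 4-exo or 5-endo modes are open), so it adds to the terminal carbon of the electron-rich enol ether 11 (C9–C10), and the nucleophilic α-silyloxy radical 12 then closes onto the β-carbon of the tethered acrylate (C7–C8) to give radical 13, which the silane reduces. The closest known reaction type is the hydride-mediated radical addition–cyclization (annulation) cascade of α-halo esters with alkenes, here polarity-matched at each stage (electrophilic, nucleophilic, electrophilic radical). The cyclohexane ring closes 6-exo-trig and thereby creates the 6-oxabicyclo[3.2.1]octan-7-one. C10 is set by addition to the planar lactone radical anti to the adjacent isopropenyl group on C5, which is also the face that carries the C6 side chain, so only this adduct can cyclize; C8 should place its silyloxy group equatorial because the axial position points into the C1–O6 lactone bridge; C7 should take the acetate arm equatorial from a chair-like transition state with the acrylate pseudo-equatorial. The step needs addition to outrun reduction of the C10 radical and ring closure to outrun reduction of 12, which excess 11, high dilution and slow addition of the slowly hydrogen-donating silane should secure; the unactivated isopropenyl group is a far poorer acceptor for 12 than the acrylate.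

**Step 8**
Reactants: 14 tert-butyl 2-[(1R,3R,4R,5R,8R)-3-[(tert-butyldimethylsilyl)oxy]-1-methyl-7-oxo-8-(prop-1-en-2-yl)-6-oxabicyclo[3.2.1]octan-4-yl]acetate
Product: 15 tert-butyl 2-[(1R,3R,4R,5R,8R)-3-[(tert-butyldimethylsilyl)oxy]-7-hydroxy-1-methyl-8-(prop-1-en-2-yl)-6-oxabicyclo[3.2.1]octan-4-yl]acetate (lactol, both epimers at the hemiacetal carbon)
Conditions: iBu2AlH (1.1 equiv), CH2Cl2, −78 °C; aqueous work-up
Reagents that add atoms: none
Why: DIBAL-H half-reduction of a lactone to the lactol at low temperature; the strained bridged lactone should react faster than the hindered tert-butyl ester.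

**Step 9**
Reactants: 15 tert-butyl 2-[(1R,3R,4R,5R,8R)-3-[(tert-butyldimethylsilyl)oxy]-7-hydroxy-1-methyl-8-(prop-1-en-2-yl)-6-oxabicyclo[3.2.1]octan-4-yl]acetate
Product: 17 (3aR,4R,6S,7R,7aR)-4-[(tert-butyldimethylsilyl)oxy]-6-methyl-7-(prop-1-en-2-yl)-6-vinylhexahydrobenzofuran-2(3H)-one, via potassium alkoxide 16 (not isolated)
Conditions: Ph3PCH3Br, KN(SiMe3)2, THF, 0 °C; then 15, 0 to 50 °C
Reagents that add atoms: methyltriphenylphosphonium bromide, C[P+](c1ccccc1)(c1ccccc1)c1ccccc1.[Br-]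
Why: Wittig methylenation of the lactol through its open hydroxy-aldehyde form installs the vinyl group (no new stereocentre), and the liberated axial C6 alkoxide should attack the tert-butyl ester in a 5-exo-trig lactonization that can only give the cis-fused γ-lactone.

**Step 10**
Reactants: 17 (3aR,4R,6S,7R,7aR)-4-[(tert-butyldimethylsilyl)oxy]-6-methyl-7-(prop-1-en-2-yl)-6-vinylhexahydrobenzofuran-2(3H)-one
Product: 19 (3R,3aR,4R,6S,7R,7aR)-4-[(tert-butyldimethylsilyl)oxy]-3-hydroxy-6-methyl-7-(prop-1-en-2-yl)-6-vinylhexahydrobenzofuran-2(3H)-one (hydroxyl expected on the exo face; the 3-epimer serves equally), via potassium enolate 18 (not isolated)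
Conditions: KN(SiMe3)2, THF, −78 °C; then 2-(benzenesulfonyl)-3-phenyloxaziridine, −78 °C
Reagents that add atoms: 2-(benzenesulfonyl)-3-phenyloxaziridine, O=S(=O)(N1OC1c1ccccc1)c1ccccc1
Why: Enolate oxidation with the Davis oxaziridine at the only acidic position (lactone α-CH2); the new carbinol centre is made planar again in step 11, so its configuration does not matter.

**Step 11**
Reactants: 19 (3R,3aR,4R,6S,7R,7aR)-4-[(tert-butyldimethylsilyl)oxy]-3-hydroxy-6-methyl-7-(prop-1-en-2-yl)-6-vinylhexahydrobenzofuran-2(3H)-one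
Product: 21 (3S,3aR,4R,6S,7R,7aR)-4-[(tert-butyldimethylsilyl)oxy]-3-hydroxy-3,6-dimethyl-7-(prop-1-en-2-yl)-6-vinylhexahydrobenzofuran-2(3H)-one, via dilithium enediolate 20 (not isolated)
Conditions: LDA (2.3 equiv), THF/DMPU, −78 to −40 °C; then MeI
Reagents that add atoms: iodomethane, CI
Why: C-methylation of the dianion of an α-hydroxy lactone; iodomethane should approach the exo (convex) face of the cis-fused bicycle, on the side of H-6/H-7 and away from C8 and its silyloxy group, which leaves the oxygen on the concave face and sets C11.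

**Step 12**
Reactants: 21 (3S,3aR,4R,6S,7R,7aR)-4-[(tert-butyldimethylsilyl)oxy]-3-hydroxy-3,6-dimethyl-7-(prop-1-en-2-yl)-6-vinylhexahydrobenzofuran-2(3H)-one
Product: 22 (3S,3aR,4R,6S,7R,7aR)-4-[(tert-butyldimethylsilyl)oxy]-3,6-dimethyl-2-oxo-7-(prop-1-en-2-yl)-6-vinyloctahydrobenzofuran-3-yl acetate
Conditions: Ac2O, DMAP (cat.), pyridine, 40 °C
Reagents that add atoms: acetic anhydride, CC(=O)OC(C)=O
Why: DMAP-catalysed acetylation of the tertiary α-hydroxy lactone, the only free hydroxyl group.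

**Step 13**
Reactants: 22 (3S,3aR,4R,6S,7R,7aR)-4-[(tert-butyldimethylsilyl)oxy]-3,6-dimethyl-2-oxo-7-(prop-1-en-2-yl)-6-vinyloctahydrobenzofuran-3-yl acetate
Product: 23 (3S,3aS,4R,6S,7R,7aR)-4-hydroxy-3,6-dimethyl-2-oxo-7-(prop-1-en-2-yl)-6-vinyloctahydrobenzofuran-3-yl acetate
Conditions: HF·pyridine, THF/pyridine, rt
Reagents that add atoms: none
Why: Fluoride cleavage of the secondary silyl ether; the tertiary acetate and the lactone should be stable to HF·pyridine.

**Step 14**
Reactants: 23 (3S,3aS,4R,6S,7R,7aR)-4-hydroxy-3,6-dimethyl-2-oxo-7-(prop-1-en-2-yl)-6-vinyloctahydrobenzofuran-3-yl acetate; 24 3-methylbut-3-enoic acid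
Product: 25 (3S,3aS,4R,6S,7R,7aR)-3-acetoxy-3,6-dimethyl-2-oxo-7-(prop-1-en-2-yl)-6-vinyloctahydrobenzofuran-4-yl 3-methylbut-3-enoate (target, CNP0106639.1)
Conditions: DCC, DMAP (5 mol%), CH2Cl2, 0 °C
Reagents that add atoms: none
Why: Steglich esterification of the equatorial secondary alcohol; low temperature and little DMAP should keep the β,γ-double bond of the acid from moving into conjugation.

**Compound list**

1 | (R)-5-(hydroxymethyl)furan-2(5H)-one | OC[C@@H]1OC(=O)C=C1 | starting material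
2 | (R)-5-{[(tert-butyldimethylsilyl)oxy]methyl}furan-2(5H)-one | CC(C)(C)[Si](C)(C)OC[C@@H]1OC(=O)C=C1 | intermediate
3 | bromomagnesium enolate of (4S,5R)-5-{[(tert-butyldimethylsilyl)oxy]methyl}-4-(prop-1-en-2-yl)dihydrofuran-2(3H)-one | CC(C)(C)[Si](C)(C)OC[C@@H]1OC(O[Mg]Br)=C[C@H]1C(C)=C | intermediate (not isolated)
4 | (3R,4S,5R)-5-{[(tert-butyldimethylsilyl)oxy]methyl}-3-methyl-4-(prop-1-en-2-yl)dihydrofuran-2(3H)-one | CC(C)(C)[Si](C)(C)OC[C@@H]1OC(=O)[C@H](C)[C@H]1C(C)=C | intermediate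
5 | lithium enolate of 4 | CC(C)(C)[Si](C)(C)OC[C@@H]1OC(O[Li])=C(C)[C@H]1C(C)=C | intermediate (not isolated)
6 | (3R,4S,5R)-3-bromo-5-{[(tert-butyldimethylsilyl)oxy]methyl}-3-methyl-4-(prop-1-en-2-yl)dihydrofuran-2(3H)-one | CC(C)(C)[Si](C)(C)OC[C@@H]1OC(=O)[C@](C)(Br)[C@H]1C(C)=C | intermediate
7 | (3R,4S,5R)-3-bromo-5-(hydroxymethyl)-3-methyl-4-(prop-1-en-2-yl)dihydrofuran-2(3H)-one | OC[C@@H]1OC(=O)[C@](C)(Br)[C@H]1C(C)=C | intermediate
8 | (2R,3S,4R)-4-bromo-4-methyl-5-oxo-3-(prop-1-en-2-yl)tetrahydrofuran-2-carbaldehyde | O=C[C@@H]1OC(=O)[C@](C)(Br)[C@H]1C(C)=C | intermediate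
9 | tert-butyl (triphenylphosphoranylidene)acetate | CC(C)(C)OC(=O)C=P(c1ccccc1)(c1ccccc1)c1ccccc1 | starting material
10 | tert-butyl (E)-3-[(2S,3S,4R)-4-bromo-4-methyl-5-oxo-3-(prop-1-en-2-yl)tetrahydrofuran-2-yl]prop-2-enoate | CC(C)(C)OC(=O)/C=C/[C@@H]1OC(=O)[C@](C)(Br)[C@H]1C(C)=C | intermediate
11 | tert-butyldimethyl(vinyloxy)silane | C=CO[Si](C)(C)C(C)(C)C | starting material
12 | open-chain α-silyloxy radical (C9–C10 formed, new chain trans to the isopropenyl group) | CC(C)(C)OC(=O)/C=C/[C@@H]1OC(=O)[C@](C)(C[CH]O[Si](C)(C)C(C)(C)C)[C@H]1C(C)=C | intermediate (not isolated)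
13 | bicyclic α-ester radical (C7–C8 formed) | O=C3[C@]1(C)C[C@@H](O[Si](C)(C)C(C)(C)C)[C@H]([CH]C(=O)OC(C)(C)C)[C@H](O3)[C@@H]1C(=C)C | intermediate (not isolated)
14 | tert-butyl 2-[(1R,3R,4R,5R,8R)-3-[(tert-butyldimethylsilyl)oxy]-1-methyl-7-oxo-8-(prop-1-en-2-yl)-6-oxabicyclo[3.2.1]octan-4-yl]acetate | O=C3[C@]1(C)C[C@@H](O[Si](C)(C)C(C)(C)C)[C@H](CC(=O)OC(C)(C)C)[C@H](O3)[C@@H]1C(=C)C | intermediate
15 | tert-butyl 2-[(1R,3R,4R,5R,8R)-3-[(tert-butyldimethylsilyl)oxy]-7-hydroxy-1-methyl-8-(prop-1-en-2-yl)-6-oxabicyclo[3.2.1]octan-4-yl]acetate (lactol, both epimers) | OC3[C@]1(C)C[C@@H](O[Si](C)(C)C(C)(C)C)[C@H](CC(=O)OC(C)(C)C)[C@H](O3)[C@@H]1C(=C)C | intermediate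
16 | potassium alkoxide of the ring-opened hydroxy ester, tert-butyl 2-[6-(silyloxy)-2-hydroxy-4-methyl-3-(prop-1-en-2-yl)-4-vinylcyclohexyl]acetate (configuration as in 17) | C=C[C@]1(C)C[C@@H](O[Si](C)(C)C(C)(C)C)[C@H](CC(=O)OC(C)(C)C)[C@H](O[K])[C@@H]1C(=C)C | intermediate (not isolated)
17 | (3aR,4R,6S,7R,7aR)-4-[(tert-butyldimethylsilyl)oxy]-6-methyl-7-(prop-1-en-2-yl)-6-vinylhexahydrobenzofuran-2(3H)-one | C=C[C@]1(C)C[C@@H](O[Si](C)(C)C(C)(C)C)[C@H]2[C@H](OC(=O)C2)[C@@H]1C(=C)C | intermediate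
18 | potassium enolate of 17 | C=C[C@]1(C)C[C@@H](O[Si](C)(C)C(C)(C)C)[C@H]2[C@H](OC(O[K])=C2)[C@@H]1C(=C)C | intermediate (not isolated)
19 | (3R,3aR,4R,6S,7R,7aR)-4-[(tert-butyldimethylsilyl)oxy]-3-hydroxy-6-methyl-7-(prop-1-en-2-yl)-6-vinylhexahydrobenzofuran-2(3H)-one | C=C[C@]1(C)C[C@@H](O[Si](C)(C)C(C)(C)C)[C@H]2[C@H](OC(=O)[C@@H]2O)[C@@H]1C(=C)C | intermediate
20 | dilithium enediolate of 19 | C=C[C@]1(C)C[C@@H](O[Si](C)(C)C(C)(C)C)[C@H]2[C@H](OC(O[Li])=C2O[Li])[C@@H]1C(=C)C | intermediate (not isolated)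
21 | (3S,3aR,4R,6S,7R,7aR)-4-[(tert-butyldimethylsilyl)oxy]-3-hydroxy-3,6-dimethyl-7-(prop-1-en-2-yl)-6-vinylhexahydrobenzofuran-2(3H)-one | C=C[C@]1(C)C[C@@H](O[Si](C)(C)C(C)(C)C)[C@H]2[C@H](OC(=O)[C@@]2(C)O)[C@@H]1C(=C)C | intermediate
22 | (3S,3aR,4R,6S,7R,7aR)-4-[(tert-butyldimethylsilyl)oxy]-3,6-dimethyl-2-oxo-7-(prop-1-en-2-yl)-6-vinyloctahydrobenzofuran-3-yl acetate | C=C[C@]1(C)C[C@@H](O[Si](C)(C)C(C)(C)C)[C@H]2[C@H](OC(=O)[C@@]2(C)OC(C)=O)[C@@H]1C(=C)C | intermediate
23 | (3S,3aS,4R,6S,7R,7aR)-4-hydroxy-3,6-dimethyl-2-oxo-7-(prop-1-en-2-yl)-6-vinyloctahydrobenzofuran-3-yl acetate | C=C[C@]1(C)C[C@@H](O)[C@H]2[C@H](OC(=O)[C@@]2(C)OC(C)=O)[C@@H]1C(=C)C | intermediate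
24 | 3-methylbut-3-enoic acid | C=C(C)CC(=O)O | starting material
25 | (3S,3aS,4R,6S,7R,7aR)-3-acetoxy-3,6-dimethyl-2-oxo-7-(prop-1-en-2-yl)-6-vinyloctahydrobenzofuran-4-yl 3-methylbut-3-enoate | C=C[C@]1(C)C[C@@H](OC(=O)CC(=C)C)[C@H]2[C@H](OC(=O)[C@@]2(C)OC(C)=O)[C@@H]1C(=C)C | target

**Step count and risks**

Total step count: 14. Longest linear sequence: 14 steps (from 1).

Steps most likely to fail:

1. Step 7. Hydrogen transfer to the C10 radical or to radical 12 may come before the bimolecular addition or the ring closure, and facial control in the 6-exo closure may be eroded. The fallback is a polar/ketyl route that sets out from 4 and comes back at 14. The lithium enolate of 4 is alkylated with (2-iodoethoxy)(tert-butyl)dimethylsilane (DMPU), again anti to the isopropenyl group, to give the bis-silyl ether lactone F1. HF·pyridine gives the diol F2, which is oxidized at once with Dess–Martin periodinane to the dialdehyde F3. One equivalent of ylide 9 at low temperature should olefinate the more electrophilic α-oxygenated aldehyde to give the acrylate aldehyde F4. SmI2 (THF, MeOH, −78 °C) then closes the cyclohexane ring by a 6-exo ketyl–olefin cyclization to the hydroxy bicyclic lactone F5, with the hydroxyl and the acetate arm trans. Silylation (TBSOTf, 2,6-lutidine) gives 14.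

2. Step 11. The dianion may undergo O-alkylation or proton transfer instead of C-alkylation, or lose facial selectivity. The fallback sets out from 19 and comes back at 21. The hydroxyl is silylated (TESOTf, 2,6-lutidine) to the triethylsilyl ether F6. Its mono-enolate (LDA, −78 °C) is methylated on the exo face to give the methylated silyl ether F7. Selective removal of the triethylsilyl group (PPTS, MeOH, 0 °C) gives 21.

3. Step 8. Hydride may attack the tert-butyl ester, or the lactone may be over-reduced to the diol. The fallback sets out from 14 and comes back at 17. The tert-butyl ester is cleaved first (TMSOTf, 2,6-lutidine, then water) to the lactone acid F8. Its carboxylate is inert to iBu2AlH (2.2 equiv, −78 °C), which gives the lactol acid F9. Excess Ph3P=CH2 gives the hydroxy acid F10, which lactonizes on acidification (or with a carbodiimide) to 17.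

**Further compounds**

F1 | step 7 | lactone 4 alkylated at C-3 with a 2-[(tert-butyldimethylsilyl)oxy]ethyl group trans to the isopropenyl group | CC(C)(C)[Si](C)(C)OC[C@@H]1OC(=O)[C@](C)(CCO[Si](C)(C)C(C)(C)C)[C@H]1C(C)=C
F2 | step 7 | 3-(2-hydroxyethyl)-5-(hydroxymethyl)-3-methyl-4-(prop-1-en-2-yl)dihydrofuran-2(3H)-one (diol from F1) | OC[C@@H]1OC(=O)[C@](C)(CCO)[C@H]1C(C)=C
F3 | step 7 | 4-methyl-5-oxo-4-(2-oxoethyl)-3-(prop-1-en-2-yl)tetrahydrofuran-2-carbaldehyde (dialdehyde from F2) | O=C[C@@H]1OC(=O)[C@](C)(CC=O)[C@H]1C(C)=C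
F4 | step 7 | tert-butyl (E)-3-[4-methyl-5-oxo-4-(2-oxoethyl)-3-(prop-1-en-2-yl)tetrahydrofuran-2-yl]prop-2-enoate | CC(C)(C)OC(=O)/C=C/[C@@H]1OC(=O)[C@](C)(CC=O)[C@H]1C(C)=C
F5 | step 7 | tert-butyl 2-[3-hydroxy-1-methyl-7-oxo-8-(prop-1-en-2-yl)-6-oxabicyclo[3.2.1]octan-4-yl]acetate (desilyl 14) | O=C3[C@]1(C)C[C@@H](O)[C@H](CC(=O)OC(C)(C)C)[C@H](O3)[C@@H]1C(=C)C
F6 | step 11 | triethylsilyl ether of 19 | C=C[C@]1(C)C[C@@H](O[Si](C)(C)C(C)(C)C)[C@H]2[C@H](OC(=O)[C@@H]2O[Si](CC)(CC)CC)[C@@H]1C(=C)C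
F7 | step 11 | triethylsilyl ether of 21 | C=C[C@]1(C)C[C@@H](O[Si](C)(C)C(C)(C)C)[C@H]2[C@H](OC(=O)[C@@]2(C)O[Si](CC)(CC)CC)[C@@H]1C(=C)C
F8 | step 8 | 2-[3-[(tert-butyldimethylsilyl)oxy]-1-methyl-7-oxo-8-(prop-1-en-2-yl)-6-oxabicyclo[3.2.1]octan-4-yl]acetic acid | O=C3[C@]1(C)C[C@@H](O[Si](C)(C)C(C)(C)C)[C@H](CC(=O)O)[C@H](O3)[C@@H]1C(=C)C
F9 | step 8 | 2-[3-[(tert-butyldimethylsilyl)oxy]-7-hydroxy-1-methyl-8-(prop-1-en-2-yl)-6-oxabicyclo[3.2.1]octan-4-yl]acetic acid (lactol) | OC3[C@]1(C)C[C@@H](O[Si](C)(C)C(C)(C)C)[C@H](CC(=O)O)[C@H](O3)[C@@H]1C(=C)C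
F10 | step 8 | 2-[6-[(tert-butyldimethylsilyl)oxy]-2-hydroxy-4-methyl-3-(prop-1-en-2-yl)-4-vinylcyclohexyl]acetic acid | C=C[C@]1(C)C[C@@H](O[Si](C)(C)C(C)(C)C)[C@H](CC(=O)O)[C@H](O)[C@@H]1C(=C)C
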